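## Retrosynthetic overview

1. The target is the C1-hydroxylated [4+2] dimer of a single monomer, 8-epi-xanthatin; the last bond made is C1–O, by γ-oxygenation of the dimer's β,γ-unsaturated ketone.
2. The dimer is cut at C3–C11′ and C5–C13′ (central cyclohexene and spiro centre), a head-to-head union of two monomer molecules.
3. The monomer's dienone side chain comes from Heck vinylation of a cycloheptenyl triflate with methyl vinyl ketone.
4. Key step: both seven-membered rings come from one six-membered lactone ketone by one-carbon ring expansion (1,2-alkyl shift with loss of N2), ending directly in the regiodefined enol triflate.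
5. The six-membered lactone ketone comes from a Rauhut–Currier lactone annulation on a hydroxy enone made from phenol by asymmetric conjugate methylation. Ring order: six-membered carbocycle, γ-lactone, seven-membered ring, central cyclohexene.

Assumption: positions use xanthane numbering (ring C1, C5–C10; side chain C2–C4, C15; lactone C11–C13; primes for the dienophile-derived half), and the ligand enantiomer in step 2 is the one that gives the 5S product.

## Route

Step 1
Reactants: 1 phenol
Product: 3 4,4-dimethoxycyclohexa-2,5-dien-1-one, via 4-methoxyphenol 2 (not isolated)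
Conditions: PhI(OAc)2 (2.2 equiv), MeOH, 0 to 23 °C
Reagents that add atoms: methanol, CO
Why: Two successive hypervalent-iodine oxidative dearomatisations of a para-unsubstituted phenol in methanol (first para-methoxylation, then ketal formation) give the quinone monoketal; no stereocentre is formed.

Step 2
Reactants: 3 4,4-dimethoxycyclohexa-2,5-dien-1-one; 4 dimethylzinc
Product: 5 (5S)-4,4-dimethoxy-5-methylcyclohex-2-en-1-one
Conditions: Cu(OTf)2 (2 mol %), (R,S,S)-binaphthol bis(1-phenylethyl)amine phosphoramidite (4 mol %), toluene, −25 °C; aq. NH4Cl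
Reagents that add atoms: none
Why: Copper-catalysed asymmetric conjugate addition of a dialkylzinc (phosphoramidite system) desymmetrises the dienone, the ligand choosing the enantiotopic face so that the methyl-bearing carbon (future C10) is set as S; mono-addition is usual for this substrate class.

Step 3
Reactants: 5 (5S)-4,4-dimethoxy-5-methylcyclohex-2-en-1-one
Product: 7 (4R,6S)-4-hydroxy-6-methylcyclohex-2-en-1-one, via allylic alcohol ketal 6 (not isolated)
Conditions: NaBH4, CeCl3·7H2O, MeOH, −78 °C; then 1 M aq. HCl, THF, 0 °C
Reagents that add atoms: water, O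
Why: Luche 1,2-reduction delivers hydride to the carbonyl face anti to the C5 methyl, giving the 1,3-cis alcohol (new carbinol centre R, future C8), and acid hydrolysis of the ketal then transposes the enone.

Step 4
Reactants: 7 (4R,6S)-4-hydroxy-6-methylcyclohex-2-en-1-one; 8 acryloyl chloride
Product: 9 (1R,5S)-5-methyl-4-oxocyclohex-2-en-1-yl prop-2-enoate
Conditions: i-Pr2NEt, DMAP (5 mol %), CH2Cl2, −78 to −20 °C
Reagents that add atoms: none
Why: Simple O-acylation of the secondary allylic alcohol with an acid chloride at low temperature; no stereocentre is touched.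

Step 5
Reactants: 9 (1R,5S)-5-methyl-4-oxocyclohex-2-en-1-yl prop-2-enoate
Product: 10 (3aR,6S,7aR)-6-methyl-3-methylidenehexahydro-1-benzofuran-2,5-dione
Conditions: PMe3 (20 mol %), t-AmOH (0.05 M), 23 °C
Reagents that add atoms: none
Why: Intramolecular Rauhut–Currier reaction (phosphine adds to the acrylate, its α-carbon attacks the enone β-carbon in a five-membered closure, and phosphine is expelled to restore the exo-methylene); the ester tether forces the new C–C bond onto the oxygen-bearing face, so the ring-fusion centre (3aR, future C7) is cis to C–O.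

Step 6
Reactants: 10 (3aR,6S,7aR)-6-methyl-3-methylidenehexahydro-1-benzofuran-2,5-dione; 11 (trimethylsilyl)diazomethane
Product: 14 (3aR,7S,8aR)-7-methyl-3-methylidene-2-oxo-3,3a,4,7,8,8a-hexahydro-2H-cyclohepta[b]furan-6-yl trifluoromethanesulfonate, via beta-ketosilane 12 (not isolated), via trimethylsilyl enol ether 13 (not isolated)
Conditions: Sc(OTf)3 (10 mol %), CH2Cl2, −45 to 0 °C (11 added over 2 h); then PhNTf2, CsF, DME, 0 to 23 °C; aq. NH4Cl
Reagents that add atoms: N-phenylbis(trifluoromethanesulfonimide), O=S(=O)(N(c1ccccc1)S(=O)(=O)C(F)(F)F)C(F)(F)F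
Why: Proposed new method: a one-flask ring-expanding enol triflation in which the nucleophilic carbon of 11 adds to the Sc(OTf)3-bound ketone, the less substituted α-carbon (C6) undergoes 1,2-shift with loss of N2 to give the seven-membered β-ketosilane 12, silicon relays to oxygen (1,3-Brook) to give the regiodefined enol silane 13 (which also blocks a second insertion), and fluoride then releases the C1–C5 enolate straight into PhNTf2; the α-methylene lactone should survive because Lewis-acid-mediated carbonyl addition at −45 °C under slow addition outruns the uncatalysed dipolar cycloaddition of 11 to the acrylate, and no stereocentre is formed or exposed (C10 is never part of a free enolate); the closest known reaction types are the Lewis-acid-catalysed diazoalkane homologation of cycloalkanones (Tiffeneau–Demjanov-type 1,2-shift) and the fluoride-mediated conversion of enol silanes into enol triflates, which have not been run in tandem or on a ketone carrying an α-methylene lactone.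

Step 7
Reactants: 14 (3aR,7S,8aR)-7-methyl-3-methylidene-2-oxo-3,3a,4,7,8,8a-hexahydro-2H-cyclohepta[b]furan-6-yl trifluoromethanesulfonate; 15 methyl vinyl ketone
Product: 16 8-epi-xanthatin, (3aR,7S,8aR)-7-methyl-3-methylidene-6-[(1E)-3-oxobut-1-en-1-yl]-3,3a,4,7,8,8a-hexahydro-2H-cyclohepta[b]furan-2-one
Conditions: 15 (5 equiv), Pd(OAc)2 (5 mol %), PPh3 (10 mol %), Et3N, DMF, 60 °C
Reagents that add atoms: none
Why: Mizoroki–Heck reaction (oxidative addition to the enol triflate, insertion of 15 at its unsubstituted terminus, syn β-hydride elimination) gives the (E)-dienone, the 1,1-disubstituted methylene lactone being a much slower acceptor than the excess monosubstituted enone; no stereocentre changes.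

Step 8
Reactants: 16 8-epi-xanthatin (two molecules)
Product: 17 Diels–Alder dimer of 16 (β,γ-unsaturated ketone; C1=C2 alkene; SMILES in list)
Conditions: neat melt, BHT (5 mol %), 110 °C, sealed tube, Ar, 36 h; unreacted 16 recovered
Reagents that add atoms: none
Why: Thermal Diels–Alder dimerisation (the presumed biogenetic union) joins the diene C5=C1–C2=C3 of one molecule to the exocyclic C11′=C13′ of a second with ortho regiochemistry (C3–C11′, C5–C13′), endo lactone carbonyl, attack on the convex face of the cis-fused lactone (syn to H-7′) and on the β-face of the diene, which sets C3, C5 and the spiro carbon C11′ in one event.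

Step 9
Reactants: 17 Diels–Alder dimer of 16
Product: 19 target (1β-hydroxy-2-en-4-one dimer; SMILES as given), via C1 hydroperoxide 18 (not isolated)
Conditions: O2 (1 atm), DBU (0.5 equiv), THF, 0 °C; then PPh3 (1.2 equiv), 0 °C
Reagents that add atoms: dioxygen, O=O
Why: γ-Selective enolate autoxidation followed by phosphine reduction of the hydroperoxide: DBU removes the doubly activated H-3, O2 is captured at C1 of the dienolate with axial C–O bond formation anti to H-5 (OH β, trans ring fusion, the outcome known for ring-fusion carbons of β,γ-unsaturated ketones), which moves the alkene into conjugation (C2=C3), and PPh3 reduces 18 to the tertiary alcohol.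

## Compound list

1 | phenol | Oc1ccccc1 | starting material
2 | 4-methoxyphenol | COc1ccc(O)cc1 | intermediate (not isolated)
3 | 4,4-dimethoxycyclohexa-2,5-dien-1-one | COC1(OC)C=CC(=O)C=C1 | intermediate
4 | dimethylzinc | C[Zn]C | starting material
5 | (5S)-4,4-dimethoxy-5-methylcyclohex-2-en-1-one | O=C1C[C@H](C)C(OC)(OC)C=C1 | intermediate
6 | (1R,5S)-4,4-dimethoxy-5-methylcyclohex-2-en-1-ol (OH cis to methyl) | O[C@@H]1C[C@H](C)C(OC)(OC)C=C1 | intermediate (not isolated)
7 | (4R,6S)-4-hydroxy-6-methylcyclohex-2-en-1-one (cis) | O[C@@H]1C[C@H](C)C(=O)C=C1 | intermediate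
8 | acryloyl chloride (prop-2-enoyl chloride) | C=CC(Cl)=O | starting material
9 | (1R,5S)-5-methyl-4-oxocyclohex-2-en-1-yl prop-2-enoate | C=CC(=O)O[C@@H]1C[C@H](C)C(=O)C=C1 | intermediate
10 | (3aR,6S,7aR)-6-methyl-3-methylidenehexahydro-1-benzofuran-2,5-dione (cis-fused lactone; methyl cis to lactone oxygen) | C=C1C(=O)O[C@@H]2C[C@H](C)C(=O)C[C@H]12 | intermediate
11 | (trimethylsilyl)diazomethane | C[Si](C)(C)C=[N+]=[N-] | starting material
12 | (3aR,7S,8aR)-7-methyl-3-methylidene-5-(trimethylsilyl)hexahydro-2H-cyclohepta[b]furan-2,6(3H)-dione (β-ketosilane; C5 epimers) | C=C1C(=O)O[C@@H]2C[C@H](C)C(=O)C([Si](C)(C)C)C[C@H]12 | intermediate (not isolated)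
13 | (3aR,7S,8aR)-7-methyl-3-methylidene-6-(trimethylsilyloxy)-3,3a,4,7,8,8a-hexahydro-2H-cyclohepta[b]furan-2-one | C=C1C(=O)O[C@@H]2C[C@H](C)C(O[Si](C)(C)C)=CC[C@H]12 | intermediate (not isolated)
14 | (3aR,7S,8aR)-7-methyl-3-methylidene-2-oxo-3,3a,4,7,8,8a-hexahydro-2H-cyclohepta[b]furan-6-yl trifluoromethanesulfonate | C=C1C(=O)O[C@@H]2C[C@H](C)C(OS(=O)(=O)C(F)(F)F)=CC[C@H]12 | intermediate
15 | methyl vinyl ketone (but-3-en-2-one) | C=CC(C)=O | starting material
16 | 8-epi-xanthatin, (3aR,7S,8aR)-7-methyl-3-methylidene-6-[(1E)-3-oxobut-1-en-1-yl]-3,3a,4,7,8,8a-hexahydro-2H-cyclohepta[b]furan-2-one (cis lactone; O-8, C11 and C14 all β) | C=C1C(=O)O[C@@H]2C[C@H](C)C(/C=C/C(C)=O)=CC[C@H]12 | intermediate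
17 | Diels–Alder dimer of 16: central cyclohexene from C5=C1–C2=C3 of unit A and C11′=C13′ of unit B (bonds C3–C11′ and C5–C13′); C1=C2 alkene; 3-acetyl with H-3 cis to H-5 (H-5 α); spiro C11′ with C3 syn to H-7′ and lactone carbonyl syn to the acetyl; unit B keeps its (E)-dienone | C=C1C(=O)O[C@@H]2C[C@H](C)C3=C[C@H](C(C)=O)[C@@]4(C[C@@H]3C[C@H]12)C(=O)O[C@@H]1C[C@H](C)C(/C=C/C(C)=O)=CC[C@@H]14 | intermediate
18 | C1 β-hydroperoxide of the dimer (C2=C3 conjugated with the C4 ketone; OOH anti to H-5) | C=C1C(=O)O[C@@H]2C[C@H](C)[C@@]3(OO)C=C(C(C)=O)[C@@]4(C[C@@H]3C[C@H]12)C(=O)O[C@@H]1C[C@H](C)C(/C=C/C(C)=O)=CC[C@@H]14 | intermediate (not isolated)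
19 | CNP0168949.1: 1β-hydroxy dimer (tertiary OH at C1 anti to H-5; C2=C3–C4=O enone; spiro lactone at C11′; unit B with (E)-dienone) | C=C1C(=O)O[C@@H]2C[C@H](C)[C@@]3(O)C=C(C(C)=O)[C@@]4(C[C@@H]3C[C@H]12)C(=O)O[C@@H]1C[C@H](C)C(/C=C/C(C)=O)=CC[C@@H]14 | target

## Step count and risks

Total step count: 9. Longest linear sequence: 9 steps (phenol to 19; step 8 uses two molecules of 16).

Three steps most likely to fail:

**Step 6 (the proposed ring-expanding enol triflation).** The risks are dipolar cycloaddition of 11 to the methylene lactone, migration of the wrong α-carbon, and enolate scrambling before triflation. The fallback uses only known chemistry, sets out from 10 and comes back at 14. The exo-methylene of 10 is masked as its dimethylamine conjugate adduct, (3aR,6S,7aR)-3-[(dimethylamino)methyl]-6-methylhexahydro-1-benzofuran-2,5-dione F1 (Me2NH, THF, 0 °C; C3 epimers). The ketone is then homologated in the established stepwise way with 11 and BF3·OEt2 (2.2 equiv, CH2Cl2, −78 °C) to the amino β-ketosilane F2. Protodesilylation (Bu4NF, AcOH) gives the amino cycloheptanone F3. The less substituted enol triflate, amino triflate F4, is formed under kinetic control (KN(SiMe3)2, PhNTf2, THF, −78 °C). Quaternisation with MeI and elimination with aqueous NaHCO3 restore the methylene lactone and give 14.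

**Step 8 (thermal dimerisation).** The risks are oligomerisation, competing dimer modes and low conversion of an electron-poor diene. The fallback sets out from 16 and 14 and comes back at 17. Monomer 16 is heated (110 °C, BHT) with 5 equiv of triflate 14, which can act only as dienophile, so that 16 is the sole diene and the crossed mode is statistically favoured, giving the crossed adduct triflate F5. Its enol triflate is then vinylated with 15 under amine-free Heck conditions (Pd(OAc)2, Bu4NCl, NaHCO3, DMF, 50 °C) to give 17.

**Step 9 (γ-oxygenation).** The risks are the facial selectivity at C1, base-induced conjugation of the β,γ-enone without oxygenation, and base damage to the two methylene lactones. The fallback sets out from 17 and comes back at 19. Compound 17 is converted into its tert-butyldimethylsilyl dienol ether F6 (TBSOTf 1.05 equiv, Et3N, CH2Cl2, −78 °C; the doubly activated H-3 is removed first; enol ether geometry is of no consequence). The remote C1=C2 bond is then oxidised with dimethyldioxirane in acetone at −78 °C, the classical dienol ether to γ-hydroxy enone oxidation, and work-up with HF·pyridine gives 19.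

Further compounds
F1 | step 6 | (3aR,6S,7aR)-3-[(dimethylamino)methyl]-6-methylhexahydro-1-benzofuran-2,5-dione (C3 epimers) | CN(C)CC1C(=O)O[C@@H]2C[C@H](C)C(=O)C[C@H]12
F2 | step 6 | (3aR,7S,8aR)-3-[(dimethylamino)methyl]-7-methyl-5-(trimethylsilyl)hexahydro-2H-cyclohepta[b]furan-2,6(3H)-dione (C3 and C5 epimers) | CN(C)CC1C(=O)O[C@@H]2C[C@H](C)C(=O)C([Si](C)(C)C)C[C@H]12
F3 | step 6 | (3aR,7S,8aR)-3-[(dimethylamino)methyl]-7-methylhexahydro-2H-cyclohepta[b]furan-2,6(3H)-dione (C3 epimers) | CN(C)CC1C(=O)O[C@@H]2C[C@H](C)C(=O)CC[C@H]12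
F4 | step 6 | (3aR,7S,8aR)-3-[(dimethylamino)methyl]-7-methyl-2-oxo-3,3a,4,7,8,8a-hexahydro-2H-cyclohepta[b]furan-6-yl trifluoromethanesulfonate (C3 epimers) | CN(C)CC1C(=O)O[C@@H]2C[C@H](C)C(OS(=O)(=O)C(F)(F)F)=CC[C@H]12
F5 | step 8 | crossed Diels–Alder adduct of 16 (diene) and 14 (dienophile): as 17 but with an enol triflate in place of the dienone side chain of unit B | C=C1C(=O)O[C@@H]2C[C@H](C)C3=C[C@H](C(C)=O)[C@@]4(C[C@@H]3C[C@H]12)C(=O)O[C@@H]1C[C@H](C)C(OS(=O)(=O)C(F)(F)F)=CC[C@@H]14
F6 | step 9 | tert-butyldimethylsilyl dienol ether of 17 (C1=C2–C3=C4(OSi) diene; enol ether geometry undefined) | C=C1C(=O)O[C@@H]2C[C@H](C)C3=CC(=C(C)O[Si](C)(C)C(C)(C)C)[C@@]4(C[C@@H]3C[C@H]12)C(=O)O[C@@H]1C[C@H](C)C(/C=C/C(C)=O)=CC[C@@H]14
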